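Ring A is built last, not bought. Its adjacent carbons C7a and C3a carry O1 and C3 of the dihydrofuran ring, so the O1–C2–C3 unit can serve as a three-atom tether between a pyridazine carbon and an alkyne. Heating lets the terminal alkyne add across ring positions 3 and 6 of an ester-activated 3-alkoxy-4-methoxypyridazine; loss of N2 then gives the benzene ring. This single operation forms C7a–C3a and C5–C4, closes ring A and the dihydrofuran ring, and leaves OMe on C7 and the ester on C5. The precursor is the pyridazinyl ether of an anti homopropargylic alcohol whose two stereocentres, the future C2 and C3, are set beforehand by a chiral allenylzinc addition.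

Key step: step 9

Remark on the chemistry (design): the hydroxymethyl group is carried as a triisopropylsilyl ether, because a 1,3-related secondary alkoxide is generated before the key step and a smaller silyl group could migrate to it; the alkyne is unmasked before the ether is made.

Remark on the chemistry (assumptions): palladium is taken to insert into the chloride of the dichloropyridazine that is remote from the methoxy group, and the stereochemical senses of the transfer hydrogenation and of the allenylzinc addition are taken from the accepted transition-state models.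

Step 1
Reactants: 1 ethyl glycolate
Product: 2 ethyl 2-[(triisopropylsilyl)oxy]acetate
Conditions: i-Pr3SiCl, imidazole, DMF, 0 °C to rt
Reagents that add atoms: chlorotriisopropylsilane, CC(C)[Si](Cl)(C(C)C)C(C)C
Why: Imidazole-promoted silylation of a primary alcohol is routine, and the bulky silyl group is chosen because it resists base-induced 1,3-migration in step 8 and heat in step 9.

Step 2
Reactants: 2 ethyl 2-[(triisopropylsilyl)oxy]acetate; 3 ethynyltrimethylsilane
Product: 5 1-[(triisopropylsilyl)oxy]-4-(trimethylsilyl)but-3-yn-2-one, via lithium (trimethylsilyl)acetylide 4 (not isolated)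
Conditions: 3, n-BuLi, THF, −78 °C; then BF3·OEt2, then 2, −78 °C; aq. NH4Cl
Reagents that add atoms: none
Why: In this Yamaguchi-type acylation the BF3-activated acetylide adds once to the α-oxygenated ester and the tetrahedral intermediate collapses only on work-up, so the ynone should not be attacked a second time.

Step 3
Reactants: 5 1-[(triisopropylsilyl)oxy]-4-(trimethylsilyl)but-3-yn-2-one
Product: 6 (S)-1-[(triisopropylsilyl)oxy]-4-(trimethylsilyl)but-3-yn-2-ol
Conditions: Ru[(R,R)-TsNCH(Ph)CH(Ph)NH](p-cymene) (1 mol%), i-PrOH, rt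
Reagents that add atoms: none
Why: In this Noyori asymmetric transfer hydrogenation the alkyne takes the place of the aryl group in the CH/π-controlled transition state, so the (R,R)-ligand should deliver hydride to the face that gives the S carbinol (S because CH2OSi outranks the alkynyl group), and the base-free medium leaves the C–SiMe3 bond intact.

Step 4
Reactants: 6 (S)-1-[(triisopropylsilyl)oxy]-4-(trimethylsilyl)but-3-yn-2-ol
Product: 7 (S)-1-[(triisopropylsilyl)oxy]-4-(trimethylsilyl)but-3-yn-2-yl methanesulfonate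
Conditions: MsCl, Et3N, CH2Cl2, −78 to 0 °C
Reagents that add atoms: methanesulfonyl chloride, CS(=O)(=O)Cl
Why: O-Sulfonylation of a secondary propargylic alcohol does not touch the C–O bond, so the configuration is retained.

Step 5
Reactants: 7 (S)-1-[(triisopropylsilyl)oxy]-4-(trimethylsilyl)but-3-yn-2-yl methanesulfonate; 8 3,4-dimethoxybenzaldehyde
Product: 10 (1S,2R)-1-(3,4-dimethoxyphenyl)-2-{[(triisopropylsilyl)oxy]methyl}-4-(trimethylsilyl)but-3-yn-1-ol, via allenylzinc 9 (not isolated)
Conditions: Pd(OAc)2 (5 mol%), PPh3 (5 mol%), Et2Zn (3 equiv), THF, −78 to −20 °C; aq. NH4Cl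
Reagents that add atoms: none
Why: In this Marshall–Tamaru propargylation zerovalent palladium displaces the mesylate in an anti SN2′ sense, transmetalation with Et2Zn gives the configurationally defined allenylzinc 9, and its syn SE2′ addition through a chair-like cyclic transition state with the aldehyde aryl group equatorial should set the propargylic carbon as R (net inversion at the mesylate carbon) and the carbinol carbon as S (anti).

Step 6
Reactants: 10 (1S,2R)-1-(3,4-dimethoxyphenyl)-2-{[(triisopropylsilyl)oxy]methyl}-4-(trimethylsilyl)but-3-yn-1-ol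
Product: 11 (1S,2R)-1-(3,4-dimethoxyphenyl)-2-{[(triisopropylsilyl)oxy]methyl}but-3-yn-1-ol
Conditions: K2CO3 (0.2 equiv), MeOH, rt
Reagents that add atoms: none
Why: Base-catalysed methanolysis (protodesilylation) should cleave only the alkynyl C–Si bond, since the hindered silyl ether and both stereocentres are inert to K2CO3 in methanol.

Step 7
Reactants: 12 3,6-dichloro-4-methoxypyridazine
Product: 13 methyl 6-chloro-5-methoxypyridazine-3-carboxylate
Conditions: CO (3 bar), Pd(dppf)Cl2 (3 mol%), Et3N, MeOH, 60 °C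
Reagents that add atoms: carbon monoxide, [C-]#[O+]; methanol, CO
Why: In this palladium-catalysed methoxycarbonylation (Heck carbonylation) oxidative addition should prefer the C6–Cl bond, which is unhindered and not deactivated by resonance donation from an adjacent methoxy group as the C3–Cl bond is, and the site of reaction is to be confirmed by an NOE experiment between OMe and the ring proton before use.

Step 8
Reactants: 11 (1S,2R)-1-(3,4-dimethoxyphenyl)-2-{[(triisopropylsilyl)oxy]methyl}but-3-yn-1-ol; 13 methyl 6-chloro-5-methoxypyridazine-3-carboxylate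
Product: 15 methyl 6-{[(1S,2R)-1-(3,4-dimethoxyphenyl)-2-{[(triisopropylsilyl)oxy]methyl}but-3-yn-1-yl]oxy}-5-methoxypyridazine-3-carboxylate, via sodium alkoxide 14 (not isolated)
Conditions: NaN(SiMe3)2 (1.05 equiv), THF, −78 °C; then 13, −78 to 0 °C
Reagents that add atoms: none
Why: In this nucleophilic aromatic substitution (addition–elimination) the only chloride of 13 lies next to ring nitrogen and para to the ester, so the alkoxide should displace it at low temperature with retention at the carbinol carbon (its C–O bond is not broken), while one equivalent of amide base, the cold and the bulky silyl group restrain ester attack, silyl migration and alkyne deprotonation.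

Step 9
Reactants: 15 methyl 6-{[(1S,2R)-1-(3,4-dimethoxyphenyl)-2-{[(triisopropylsilyl)oxy]methyl}but-3-yn-1-yl]oxy}-5-methoxypyridazine-3-carboxylate
Product: 17 methyl (2S,3R)-2-(3,4-dimethoxyphenyl)-7-methoxy-3-{[(triisopropylsilyl)oxy]methyl}-2,3-dihydro-1-benzofuran-5-carboxylate, via bridged diazabicyclooctatriene adduct 16 (not isolated)
Conditions: mesitylene (0.02 M), 2,6-di-tert-butyl-4-methylpyridine (0.2 equiv), degassed, sealed tube, 165 °C
Reagents that add atoms: none
Why: The ester-lowered LUMO of the diazine (diene termini at the ring carbons bearing the tether oxygen and the ester) combines with the HOMO of the tethered terminal alkyne in an intramolecular inverse-electron-demand Diels–Alder reaction that forms C7a–C3a and C5–C4 and gives the bridged 2,3-diazabicyclo[2.2.2]octatriene 16, which expels N2 by a retro-Diels–Alder reaction and so aromatises ring A irreversibly. The closest known reaction type is the thermal cycloaddition of 3-(but-3-ynyloxy)pyridazines, which delivers 2,3-dihydrobenzofurans in the same way. The dihydrofuran ring closes as the five-membered ring fused to the adduct, by C–C bond formation from the diene terminus to the internal alkyne carbon (5-exo-dig with respect to the alkyne), while ring A closes as a six-membered ring in the concerted [4+2] addition and becomes aromatic on loss of N2. No lasting stereocentre is created, since the bridgeheads of 16 vanish with N2, both faces of the diazine lead to the same arene, and C2 and C3 lie on the tether and are not touched. Regiochemistry is fixed by the three-atom tether, which lets only the internal alkyne carbon reach the oxygen-bearing diazine carbon, so OMe ends on C7 and the ester on C5. The selectivity that matters is cycloaddition against heterolysis of the benzylic C–O bond, and it is served by the ester (lower temperature), the two tether substituents (reactive rotamer favoured), a non-polar solvent and a hindered pyridine that removes adventitious acid.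

Step 10
Reactants: 17 methyl (2S,3R)-2-(3,4-dimethoxyphenyl)-7-methoxy-3-{[(triisopropylsilyl)oxy]methyl}-2,3-dihydro-1-benzofuran-5-carboxylate
Product: 18 [(2S,3R)-2-(3,4-dimethoxyphenyl)-7-methoxy-3-{[(triisopropylsilyl)oxy]methyl}-2,3-dihydro-1-benzofuran-5-yl]methanol
Conditions: i-Bu2AlH (3 equiv), CH2Cl2, −78 to 0 °C; aq. potassium sodium tartrate
Reagents that add atoms: none
Why: Full hydride reduction of an aryl methyl ester to the benzylic alcohol with excess i-Bu2AlH is reliable, and the aryl ethers, the silyl ether and the stereocentres are inert to it.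

Step 11
Reactants: 18 [(2S,3R)-2-(3,4-dimethoxyphenyl)-7-methoxy-3-{[(triisopropylsilyl)oxy]methyl}-2,3-dihydro-1-benzofuran-5-yl]methanol
Product: 20 methyl (2E)-3-[(2S,3R)-2-(3,4-dimethoxyphenyl)-7-methoxy-3-{[(triisopropylsilyl)oxy]methyl}-2,3-dihydro-1-benzofuran-5-yl]prop-2-enoate, via aldehyde 19 (not isolated)
Conditions: MnO2 (10 equiv), Ph3P=CHCO2Me (1.3 equiv), CH2Cl2, rt to 40 °C
Reagents that add atoms: methyl (triphenylphosphoranylidene)acetate, COC(=O)C=P(c1ccccc1)(c1ccccc1)c1ccccc1
Why: In this tandem oxidation–Wittig olefination MnO2 oxidises only the benzylic alcohol, and the aldehyde 19 is trapped as it forms by the stabilised ylide, which should give the E-enoate.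

Step 12
Reactants: 20 methyl (2E)-3-[(2S,3R)-2-(3,4-dimethoxyphenyl)-7-methoxy-3-{[(triisopropylsilyl)oxy]methyl}-2,3-dihydro-1-benzofuran-5-yl]prop-2-enoate
Product: 21 (2E)-3-[(2S,3R)-2-(3,4-dimethoxyphenyl)-7-methoxy-3-{[(triisopropylsilyl)oxy]methyl}-2,3-dihydro-1-benzofuran-5-yl]prop-2-en-1-ol
Conditions: i-Bu2AlH (2.5 equiv), CH2Cl2, −78 °C; aq. potassium sodium tartrate
Reagents that add atoms: none
Why: 1,2-Reduction of an α,β-unsaturated ester with i-Bu2AlH at low temperature should give the allylic alcohol with the E geometry retained.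

Step 13
Reactants: 21 (2E)-3-[(2S,3R)-2-(3,4-dimethoxyphenyl)-7-methoxy-3-{[(triisopropylsilyl)oxy]methyl}-2,3-dihydro-1-benzofuran-5-yl]prop-2-en-1-ol
Product: 22 Hierochin B, (2E)-3-[(2S,3R)-2-(3,4-dimethoxyphenyl)-3-(hydroxymethyl)-7-methoxy-2,3-dihydro-1-benzofuran-5-yl]prop-2-en-1-ol
Conditions: Bu4NF (1.2 equiv), THF, 0 °C to rt
Reagents that add atoms: none
Why: Fluoride-induced desilylation is driven by the strong Si–F bond and should affect nothing else in the molecule.

Compound list

1 | ethyl glycolate | CCOC(=O)CO | starting material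
2 | ethyl 2-[(triisopropylsilyl)oxy]acetate | CCOC(=O)CO[Si](C(C)C)(C(C)C)C(C)C | intermediate
3 | ethynyltrimethylsilane | C#C[Si](C)(C)C | starting material
4 | lithium (trimethylsilyl)acetylide (not isolated) | [Li]C#C[Si](C)(C)C | intermediate
5 | 1-[(triisopropylsilyl)oxy]-4-(trimethylsilyl)but-3-yn-2-one | C[Si](C)(C)C#CC(=O)CO[Si](C(C)C)(C(C)C)C(C)C | intermediate
6 | (S)-1-[(triisopropylsilyl)oxy]-4-(trimethylsilyl)but-3-yn-2-ol | C[Si](C)(C)C#C[C@H](O)CO[Si](C(C)C)(C(C)C)C(C)C | intermediate
7 | (S)-1-[(triisopropylsilyl)oxy]-4-(trimethylsilyl)but-3-yn-2-yl methanesulfonate | C[Si](C)(C)C#C[C@H](OS(C)(=O)=O)CO[Si](C(C)C)(C(C)C)C(C)C | intermediate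
8 | 3,4-dimethoxybenzaldehyde | COc1ccc(C=O)cc1OC | starting material
9 | ethyl{(Sa)-4-[(triisopropylsilyl)oxy]-1-(trimethylsilyl)buta-1,2-dien-1-yl}zinc (not isolated) | CC[Zn]C([Si](C)(C)C)=[C@@]=C([H])CO[Si](C(C)C)(C(C)C)C(C)C | intermediate
10 | (1S,2R)-1-(3,4-dimethoxyphenyl)-2-{[(triisopropylsilyl)oxy]methyl}-4-(trimethylsilyl)but-3-yn-1-ol | COc1ccc([C@@H](O)[C@@H](CO[Si](C(C)C)(C(C)C)C(C)C)C#C[Si](C)(C)C)cc1OC | intermediate
11 | (1S,2R)-1-(3,4-dimethoxyphenyl)-2-{[(triisopropylsilyl)oxy]methyl}but-3-yn-1-ol | COc1ccc([C@@H](O)[C@@H](CO[Si](C(C)C)(C(C)C)C(C)C)C#C)cc1OC | intermediate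
12 | 3,6-dichloro-4-methoxypyridazine | COc1cc(Cl)nnc1Cl | starting material
13 | methyl 6-chloro-5-methoxypyridazine-3-carboxylate | COC(=O)c1cc(OC)c(Cl)nn1 | intermediate
14 | sodium (1S,2R)-1-(3,4-dimethoxyphenyl)-2-{[(triisopropylsilyl)oxy]methyl}but-3-yn-1-olate (not isolated) | COc1ccc([C@@H]([O-])[C@@H](CO[Si](C(C)C)(C(C)C)C(C)C)C#C)cc1OC.[Na+] | intermediate
15 | methyl 6-{[(1S,2R)-1-(3,4-dimethoxyphenyl)-2-{[(triisopropylsilyl)oxy]methyl}but-3-yn-1-yl]oxy}-5-methoxypyridazine-3-carboxylate | COc1ccc([C@@H](Oc2nnc(C(=O)OC)cc2OC)[C@@H](CO[Si](C(C)C)(C(C)C)C(C)C)C#C)cc1OC | intermediate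
16 | bridged 2,3-diazabicyclo[2.2.2]octa-2,5,7-triene adduct with fused dihydrofuran ring, either bridgehead configuration (not isolated) | COc1ccc([C@H]2OC34N=NC(C(=O)OC)(C=C3[C@@H]2CO[Si](C(C)C)(C(C)C)C(C)C)C=C4OC)cc1OC | intermediate
17 | methyl (2S,3R)-2-(3,4-dimethoxyphenyl)-7-methoxy-3-{[(triisopropylsilyl)oxy]methyl}-2,3-dihydro-1-benzofuran-5-carboxylate (trans) | COc1ccc([C@H]2Oc3c(OC)cc(C(=O)OC)cc3[C@@H]2CO[Si](C(C)C)(C(C)C)C(C)C)cc1OC | intermediate
18 | [(2S,3R)-2-(3,4-dimethoxyphenyl)-7-methoxy-3-{[(triisopropylsilyl)oxy]methyl}-2,3-dihydro-1-benzofuran-5-yl]methanol | COc1ccc([C@H]2Oc3c(OC)cc(CO)cc3[C@@H]2CO[Si](C(C)C)(C(C)C)C(C)C)cc1OC | intermediate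
19 | (2S,3R)-2-(3,4-dimethoxyphenyl)-7-methoxy-3-{[(triisopropylsilyl)oxy]methyl}-2,3-dihydro-1-benzofuran-5-carbaldehyde (not isolated) | COc1ccc([C@H]2Oc3c(OC)cc(C=O)cc3[C@@H]2CO[Si](C(C)C)(C(C)C)C(C)C)cc1OC | intermediate
20 | methyl (2E)-3-[(2S,3R)-2-(3,4-dimethoxyphenyl)-7-methoxy-3-{[(triisopropylsilyl)oxy]methyl}-2,3-dihydro-1-benzofuran-5-yl]prop-2-enoate | COc1ccc([C@H]2Oc3c(OC)cc(/C=C/C(=O)OC)cc3[C@@H]2CO[Si](C(C)C)(C(C)C)C(C)C)cc1OC | intermediate
21 | (2E)-3-[(2S,3R)-2-(3,4-dimethoxyphenyl)-7-methoxy-3-{[(triisopropylsilyl)oxy]methyl}-2,3-dihydro-1-benzofuran-5-yl]prop-2-en-1-ol | COc1ccc([C@H]2Oc3c(OC)cc(/C=C/CO)cc3[C@@H]2CO[Si](C(C)C)(C(C)C)C(C)C)cc1OC | intermediate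
22 | Hierochin B, (2E)-3-[(2S,3R)-2-(3,4-dimethoxyphenyl)-3-(hydroxymethyl)-7-methoxy-2,3-dihydro-1-benzofuran-5-yl]prop-2-en-1-ol | COc1ccc([C@H]2Oc3c(OC)cc(/C=C/CO)cc3[C@@H]2CO)cc1OC | target

Total step count: 13.
Longest linear sequence: 12 steps (steps 1–6 and 8–13, from ethyl glycolate); step 7 is a one-step side branch.

Steps most likely to fail

Step 9. The diazine carries two donor alkoxy groups and needs a high temperature, at which heterolysis of the benzylic C–O bond may outrun the cycloaddition; the 4-methoxy group stabilises the cation and the ester-bearing pyridazinone is a good leaving group. The consequences would be elimination, oxygen-to-nitrogen transfer of the benzylic group or epimerisation at C2. The fallback keeps the ring construction but runs it on a substrate whose para oxygen is an electron-withdrawing sulfonate during the thermal step. It sets out from 7. Vanillin is tosylated (TsCl, Et3N, CH2Cl2) to 4-formyl-2-methoxyphenyl 4-methylbenzenesulfonate F1. F1 and 7 under the conditions of step 5 should give 4-[(1S,2R)-1-hydroxy-2-{[(triisopropylsilyl)oxy]methyl}-4-(trimethylsilyl)but-3-yn-1-yl]-2-methoxyphenyl 4-methylbenzenesulfonate F2. K2CO3 in MeOH then gives 4-[(1S,2R)-1-hydroxy-2-{[(triisopropylsilyl)oxy]methyl}but-3-yn-1-yl]-2-methoxyphenyl 4-methylbenzenesulfonate F3. NaN(SiMe3)2 and 13 as in step 8 give methyl 5-methoxy-6-{[(1S,2R)-1-[3-methoxy-4-(tosyloxy)phenyl]-2-{[(triisopropylsilyl)oxy]methyl}but-3-yn-1-yl]oxy}pyridazine-3-carboxylate F4, in which benzylic ionisation is disfavoured. Thermolysis as in step 9 gives methyl (2S,3R)-7-methoxy-2-[3-methoxy-4-(tosyloxy)phenyl]-3-{[(triisopropylsilyl)oxy]methyl}-2,3-dihydro-1-benzofuran-5-carboxylate F5. Mg in MeOH cleaves the aryl sulfonate to methyl (2S,3R)-2-(4-hydroxy-3-methoxyphenyl)-7-methoxy-3-{[(triisopropylsilyl)oxy]methyl}-2,3-dihydro-1-benzofuran-5-carboxylate F6, and MeI with K2CO3 in acetone returns the route to 17.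

Step 5. Electron-rich aromatic aldehydes react through a late transition state in which the chair arrangement loses part of its advantage, so simple diastereoselection at the carbinol carbon may be poor while chirality transfer to the propargylic carbon stays intact. The fallback gives up kinetic control of that centre and corrects it after ring construction, where C2 of the dihydrobenzofuran is the only centre that can ionise. It sets out from 7 and 8. The syn isomer (1R,2R)-1-(3,4-dimethoxyphenyl)-2-{[(triisopropylsilyl)oxy]methyl}-4-(trimethylsilyl)but-3-yn-1-ol F7, formed beside 10, is carried through steps 6, 8 and 9. This gives in turn (1R,2R)-1-(3,4-dimethoxyphenyl)-2-{[(triisopropylsilyl)oxy]methyl}but-3-yn-1-ol F8, then methyl 6-{[(1R,2R)-1-(3,4-dimethoxyphenyl)-2-{[(triisopropylsilyl)oxy]methyl}but-3-yn-1-yl]oxy}-5-methoxypyridazine-3-carboxylate F9, then the cis ester methyl (2R,3R)-2-(3,4-dimethoxyphenyl)-7-methoxy-3-{[(triisopropylsilyl)oxy]methyl}-2,3-dihydro-1-benzofuran-5-carboxylate F10. Treatment of F10 (or of its mixture with 17) with BF3·OEt2 in CH2Cl2 at 0 °C should open the C2–O1 bond reversibly to the dimethoxybenzyl cation and reclose it to the more stable trans isomer, so the route is rejoined at 17.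

Step 8. The free secondary alkoxide may attack the methyl ester, may pass the silyl group to itself so that the primary oxygen is arylated instead, or may be too hindered to displace a chloride flanked by a methoxy group. The fallback avoids a free alkoxide by forming the ether through palladium-catalysed C–O cross-coupling under a weak base, with the alkyne still masked. It sets out from 10. Coupling of 10 with 13 (Pd2(dba)3, RockPhos, Cs2CO3, toluene, 80 °C) should give methyl 6-{[(1S,2R)-1-(3,4-dimethoxyphenyl)-2-{[(triisopropylsilyl)oxy]methyl}-4-(trimethylsilyl)but-3-yn-1-yl]oxy}-5-methoxypyridazine-3-carboxylate F11. Protodesilylation with catalytic AgNO3 in aqueous acetone, which exposes the pyridazinyl ether to no alkoxide, then rejoins the route at 15 and bypasses 11.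

Further compounds
F1 | step 9 | 4-formyl-2-methoxyphenyl 4-methylbenzenesulfonate | COc1cc(C=O)ccc1OS(=O)(=O)c1ccc(C)cc1
F2 | step 9 | 4-[(1S,2R)-1-hydroxy-2-{[(triisopropylsilyl)oxy]methyl}-4-(trimethylsilyl)but-3-yn-1-yl]-2-methoxyphenyl 4-methylbenzenesulfonate | COc1cc([C@@H](O)[C@@H](CO[Si](C(C)C)(C(C)C)C(C)C)C#C[Si](C)(C)C)ccc1OS(=O)(=O)c1ccc(C)cc1
F3 | step 9 | 4-[(1S,2R)-1-hydroxy-2-{[(triisopropylsilyl)oxy]methyl}but-3-yn-1-yl]-2-methoxyphenyl 4-methylbenzenesulfonate | COc1cc([C@@H](O)[C@@H](CO[Si](C(C)C)(C(C)C)C(C)C)C#C)ccc1OS(=O)(=O)c1ccc(C)cc1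
F4 | step 9 | methyl 5-methoxy-6-{[(1S,2R)-1-[3-methoxy-4-(tosyloxy)phenyl]-2-{[(triisopropylsilyl)oxy]methyl}but-3-yn-1-yl]oxy}pyridazine-3-carboxylate | COc1cc([C@@H](Oc2nnc(C(=O)OC)cc2OC)[C@@H](CO[Si](C(C)C)(C(C)C)C(C)C)C#C)ccc1OS(=O)(=O)c1ccc(C)cc1
F5 | step 9 | methyl (2S,3R)-7-methoxy-2-[3-methoxy-4-(tosyloxy)phenyl]-3-{[(triisopropylsilyl)oxy]methyl}-2,3-dihydro-1-benzofuran-5-carboxylate | COc1cc([C@H]2Oc3c(OC)cc(C(=O)OC)cc3[C@@H]2CO[Si](C(C)C)(C(C)C)C(C)C)ccc1OS(=O)(=O)c1ccc(C)cc1
F6 | step 9 | methyl (2S,3R)-2-(4-hydroxy-3-methoxyphenyl)-7-methoxy-3-{[(triisopropylsilyl)oxy]methyl}-2,3-dihydro-1-benzofuran-5-carboxylate | COc1cc([C@H]2Oc3c(OC)cc(C(=O)OC)cc3[C@@H]2CO[Si](C(C)C)(C(C)C)C(C)C)ccc1O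
F7 | step 5 | (1R,2R)-1-(3,4-dimethoxyphenyl)-2-{[(triisopropylsilyl)oxy]methyl}-4-(trimethylsilyl)but-3-yn-1-ol | COc1ccc([C@H](O)[C@@H](CO[Si](C(C)C)(C(C)C)C(C)C)C#C[Si](C)(C)C)cc1OC
F8 | step 5 | (1R,2R)-1-(3,4-dimethoxyphenyl)-2-{[(triisopropylsilyl)oxy]methyl}but-3-yn-1-ol | COc1ccc([C@H](O)[C@@H](CO[Si](C(C)C)(C(C)C)C(C)C)C#C)cc1OC
F9 | step 5 | methyl 6-{[(1R,2R)-1-(3,4-dimethoxyphenyl)-2-{[(triisopropylsilyl)oxy]methyl}but-3-yn-1-yl]oxy}-5-methoxypyridazine-3-carboxylate | COc1ccc([C@H](Oc2nnc(C(=O)OC)cc2OC)[C@@H](CO[Si](C(C)C)(C(C)C)C(C)C)C#C)cc1OC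
F10 | step 5 | methyl (2R,3R)-2-(3,4-dimethoxyphenyl)-7-methoxy-3-{[(triisopropylsilyl)oxy]methyl}-2,3-dihydro-1-benzofuran-5-carboxylate (cis) | COc1ccc([C@@H]2Oc3c(OC)cc(C(=O)OC)cc3[C@@H]2CO[Si](C(C)C)(C(C)C)C(C)C)cc1OC
F11 | step 8 | methyl 6-{[(1S,2R)-1-(3,4-dimethoxyphenyl)-2-{[(triisopropylsilyl)oxy]methyl}-4-(trimethylsilyl)but-3-yn-1-yl]oxy}-5-methoxypyridazine-3-carboxylate | COc1ccc([C@@H](Oc2nnc(C(=O)OC)cc2OC)[C@@H](CO[Si](C(C)C)(C(C)C)C(C)C)C#C[Si](C)(C)C)cc1OC
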